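At 12 h I had to say what the flask would hold, with L and E charged nearly equal and E the limiting reagent, and two earlier runs were what I had to go on.

| setting | red | violet | flask |
|---|---|---|---|
| L | 0.10 M | 0.40 M | 0.20 M |
| E | 0.19 M | 0.19 M | 0.190 M |
| G | 0.30 M | 0.30 M | 0.300 M |
| remark | run made earlier | run made earlier |  |
| time |  |  | 12 h |

| run | time / h | L / % | Q / % |
|---|---|---|---|
| red | 0.500 | 85.0 | 14.9 |
| red | 1.33 | 68.3 | 31.5 |
| red | 3.00 | 48.7 | 51.7 |
| red | 8.00 | 24.4 | 76.5 |
| violet | 2.00 | 76.8 | 22.7 |
| violet | 4.00 | 71.2 | 29.2 |
| violet | 5.00 | 68.8 | 31.4 |
| violet | 8.00 | 63.6 | 35.9 |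

(readings scatter by 0.5 percentage points)

* part of the L that has reacted at 12 h
* share of the unused E that is free and not bound as X, at 12 h

- the earlier runs do not show how much of E is bound; that part of a forecast is a guess

L and Q added up to the charge within the scatter, so I took each L lost to have used one E. Late in the violet run, from 5.00 h to 8.00 h, the L lost per minute, divided by the L present and by the unused E, came to 0.00796 M⁻¹ min⁻¹. This working constant, L lost per minute per L and per unused E, bound or free, had stood at 0.0296 M⁻¹ min⁻¹ in the first 0.500 h of the red run, and I read the ratio, 26.9%, as the free share of the unused E.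

Because L and E are nearly equal in the flask, I could follow one line, with the constant taken midway by ratio:

one over unused E at the end = one over its charge + constant × time = one over 0.0613 M, so L reacted = 64.4%

That midway constant was the weak link, so I replaced it with a reading, the red run's from 3.00 h to 8.00 h, 0.0175 M⁻¹ min⁻¹, taken where unused E stood near the middle of the flask's path, and it gave 67.0%; I committed to that span, with 26.9% free.

The forecast stood lower than mine, at 62% (57% to 67%) and 20% (7% to 45%), with the words “The free share is a guess”.

The flask gave 64.5% reacted and 42.8% free.

    G + D → J (k = 0.376 M⁻¹ min⁻¹)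
    L + E → Q + D (k = 0.0311 M⁻¹ min⁻¹)
    E + D ⇌ X, settled at all times (K = 1000 M⁻¹)

The flask had not come to rest at 12 h. Its unused E stood at 0.0611 M, so the life of L in the flask at that moment, one over my late working constant and that unused E, reckoned to 34.3 h, longer than the time run. The neighbour flask charged with 0.11 M of E reckoned the same way to 92.4 h at 12 h, with 56.3% of its L left then. Left until 120 h, the flask went from 64.5% to 94.1% reacted.

The earlier runs and the new flask were generated by integration with made-up constants; the scatter is artificial.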